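**Retrosynthetic overview**
1. Feature: in quinone ring B the C4 carbonyl lies between C4a of ring A (the carbon ortho to the C5 oxygen) and C3–H. C4 can therefore enter as carbon monoxide, between an aryl iodide at C4a and a terminal CH2 that becomes C3.
2. Key disconnection (C4a–C4 and C4–C3): the O-methyl, methyl ester form of the target goes back to CO and a 2-iodoaryl 1-(chromon-8-yl)vinyl ketone. This ketone already holds C1, C2, the C2–C8′ bond and rings A, C and D.
3. C1–C2: the ketone comes from a Stille acylation of the 8′-(1-stannylvinyl)chromone ester with 2-iodo-3-methoxy-5-methylbenzoyl chloride. The iodine is set by directed ortho-lithiation between CO2H and OMe.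
4. Chromone half: stannane ← 8′-ethynyl ester ← 8′-iodo-5′-triflate (Sonogashira at C8′, then methoxycarbonylation at C5′) ← 5-methoxy-7-methylchromone ← 3,5-dimethoxytoluene.
5. Ring order: benzene rings A and C are bought, pyranone ring D closes in step 5, and quinone ring B closes last in step 14. Two deprotections follow.

Key step: step 14

Remark: the target SMILES has no stereocentre and no stereodescriptor. The hindered C2–C8′ axis is left unassigned, so the material is racemic if rotation proves slow.

**Route**

Step 1
Reactants: 1 3-methoxy-5-methylbenzoic acid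
Product: 3 2-iodo-3-methoxy-5-methylbenzoic acid, via dilithio benzoate 2 (not isolated)
Conditions: 2,2,6,6-tetramethylpiperidine, n-BuLi (4 equiv each), THF, 0 °C; add 1, 0 °C; I2, THF, −78 °C → rt; aq. HCl
Reagents that add atoms: iodine, II
Why: Cooperative directed ortho-metalation, in which the lithium carboxylate and the methoxy group both activate the C2–H between them, so the hindered amide base should lithiate only there (the C5 methyl is ortho to neither director, so lateral lithiation is not expected) and iodine traps the aryl anion.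

Step 2
Reactants: 3 2-iodo-3-methoxy-5-methylbenzoic acid
Product: 4 2-iodo-3-methoxy-5-methylbenzoyl chloride
Conditions: (COCl)2 (1.5 equiv), DMF (cat.), CH2Cl2, 0 °C → rt
Reagents that add atoms: oxalyl chloride, O=C(Cl)C(=O)Cl
Why: Standard acid chloride formation through the chloroiminium (Vilsmeier-type) catalyst, to which the aryl iodide and the ether are inert.

Step 3
Reactants: 5 3,5-dimethoxytoluene
Product: 7 1-(2,6-dimethoxy-4-methylphenyl)ethan-1-one, via aryllithium 6 (not isolated)
Conditions: n-BuLi (1.1 equiv), THF, 0 °C → rt; MeC(O)N(OMe)Me, −78 °C → rt; 1 M HCl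
Reagents that add atoms: N-methoxy-N-methylacetamide, CC(=O)N(C)OC
Why: Directed ortho-metalation at the carbon flanked by both methoxy groups, followed by a Weinreb ketone synthesis whose chelated tetrahedral adduct prevents a second addition.

Step 4
Reactants: 7 1-(2,6-dimethoxy-4-methylphenyl)ethan-1-one
Product: 8 1-(2-hydroxy-6-methoxy-4-methylphenyl)ethan-1-one
Conditions: BCl3 (1.1 equiv), CH2Cl2, −78 → 0 °C; H2O
Reagents that add atoms: none
Why: Chelation-assisted aryl methyl ether cleavage, in which BCl3 bound to the ketone oxygen removes one ortho methyl group through a six-membered chelate; the two methoxy groups are equivalent by symmetry, so only one product can form, and the boron chelate resists a second cleavage at this temperature.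

Step 5
Reactants: 8 1-(2-hydroxy-6-methoxy-4-methylphenyl)ethan-1-one
Product: 10 5-methoxy-7-methyl-4H-chromen-4-one, via enaminone 9 (not isolated)
Conditions: Me2NCH(OMe)2 (2 equiv), toluene, 100 °C; concentrate; conc. HCl, CH2Cl2, 40 °C
Reagents that add atoms: N,N-dimethylformamide dimethyl acetal, COC(OC)N(C)C
Why: Enaminone route to 2,3-unsubstituted chromones, in which the acetyl CH3 condenses with the amide acetal and acid then promotes conjugate addition of the phenol and loss of dimethylamine, closing ring D.

Step 6
Reactants: 10 5-methoxy-7-methyl-4H-chromen-4-one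
Product: 11 8-iodo-5-methoxy-7-methyl-4H-chromen-4-one
Conditions: N-iodosuccinimide (1.1 equiv), CF3CO2H, MeCN, 0 °C → rt, dark
Reagents that add atoms: N-iodosuccinimide, O=C1CCC(=O)N1I
Why: Electrophilic aromatic iodination, expected at C8 because it is para to the strong 5-OMe donor and ortho to O1, whereas C6 is screened by the methoxy methyl (turned away from the peri carbonyl) and by the C7 methyl, in line with the 8-halogenation of 5-alkoxychromones and 5-alkoxyflavones.

Step 7
Reactants: 11 8-iodo-5-methoxy-7-methyl-4H-chromen-4-one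
Product: 12 5-hydroxy-8-iodo-7-methyl-4H-chromen-4-one
Conditions: BCl3 (2 equiv), CH2Cl2, −78 → 0 °C; H2O
Reagents that add atoms: none
Why: Peri-carbonyl-assisted demethylation, in which the C4 oxygen and the C5 methoxy oxygen chelate boron so that the ether is cleaved under conditions that leave the aryl iodide and the pyranone untouched.

Step 8
Reactants: 12 5-hydroxy-8-iodo-7-methyl-4H-chromen-4-one
Product: 13 8-iodo-7-methyl-4-oxo-4H-chromen-5-yl trifluoromethanesulfonate
Conditions: Tf2O (1.3 equiv), pyridine (3 equiv), CH2Cl2, 0 °C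
Reagents that add atoms: triflic anhydride, O=S(=O)(OS(=O)(=O)C(F)(F)F)C(F)(F)F
Why: O-Sulfonylation of the phenol, for which the very electrophilic anhydride overcomes the hydrogen bond to the C4 carbonyl.

Step 9
Reactants: 13 8-iodo-7-methyl-4-oxo-4H-chromen-5-yl trifluoromethanesulfonate; 14 (triisopropylsilyl)acetylene
Product: 15 7-methyl-4-oxo-8-[(triisopropylsilyl)ethynyl]-4H-chromen-5-yl trifluoromethanesulfonate
Conditions: PdCl2(PPh3)2 (3 mol %), CuI (6 mol %), NEt3 (3 equiv), THF, rt → 40 °C
Reagents that add atoms: none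
Why: Sonogashira coupling, chemoselective because zerovalent palladium with PPh3 inserts into the C–I bond far faster than into the C–OTf bond near room temperature.

Step 10
Reactants: 15 7-methyl-4-oxo-8-[(triisopropylsilyl)ethynyl]-4H-chromen-5-yl trifluoromethanesulfonate; 16 carbon monoxide
Product: 17 methyl 7-methyl-4-oxo-8-[(triisopropylsilyl)ethynyl]-4H-chromene-5-carboxylate
Conditions: Pd(OAc)2 (5 mol %), dppp (6 mol %), CO (1 atm), MeOH, NEt3, DMF, 70 °C
Reagents that add atoms: methanol, CO
Why: Palladium-catalysed alkoxycarbonylation of an aryl triflate with a chelating diphosphine, during which the bulky silyl group keeps the alkyne masked in warm MeOH/NEt3 so that no terminal alkyne can couple with the triflate.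

Step 11
Reactants: 17 methyl 7-methyl-4-oxo-8-[(triisopropylsilyl)ethynyl]-4H-chromene-5-carboxylate
Product: 18 methyl 8-ethynyl-7-methyl-4-oxo-4H-chromene-5-carboxylate
Conditions: Bu4NF (1.1 equiv), AcOH (1.2 equiv), THF, 0 °C
Reagents that add atoms: none
Why: Fluoride-induced protodesilylation of the alkynylsilane, buffered with acetic acid to spare the base-sensitive pyranone ring and the ester.

Step 12
Reactants: 18 methyl 8-ethynyl-7-methyl-4-oxo-4H-chromene-5-carboxylate
Product: 19 methyl 7-methyl-4-oxo-8-[1-(tributylstannyl)ethenyl]-4H-chromene-5-carboxylate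
Conditions: Bu3SnH (1.2 equiv, slow addition), PdCl2(PPh3)2 (2 mol %), THF, 0 °C → rt; NEt3-deactivated silica
Reagents that add atoms: tributyltin hydride, CCCC[SnH](CCCC)CCCC
Why: Palladium-catalysed syn-hydrostannation, in which the known effects of ortho substituents (here O1 and the C7 methyl) and of an electron-poor aryl group (ester para to the alkyne) both steer tin to the aryl-bearing carbon and should give the Markovnikov α-stannane.

Step 13
Reactants: 19 methyl 7-methyl-4-oxo-8-[1-(tributylstannyl)ethenyl]-4H-chromene-5-carboxylate; 4 2-iodo-3-methoxy-5-methylbenzoyl chloride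
Product: 20 methyl 8-[3-(2-iodo-3-methoxy-5-methylphenyl)-3-oxoprop-1-en-2-yl]-7-methyl-4-oxo-4H-chromene-5-carboxylate
Conditions: Pd2(dba)3 (2.5 mol %), P(2-furyl)3 (10 mol %), 4 (1.1 equiv), THF, rt → 45 °C
Reagents that add atoms: none
Why: Stille acylation (ketone synthesis from an acid chloride and an organostannane), in which oxidative addition into the acyl C–Cl bond should outrun insertion into the doubly ortho-flanked C–I bond at this mild temperature, the weakly donating phosphine speeds tin-to-palladium transfer, and the alkenyl group migrates in preference to butyl.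

Step 14
Reactants: 20 methyl 8-[3-(2-iodo-3-methoxy-5-methylphenyl)-3-oxoprop-1-en-2-yl]-7-methyl-4-oxo-4H-chromene-5-carboxylate; 16 carbon monoxide
Product: 21 methyl 8-(5-methoxy-7-methyl-1,4-dioxo-1,4-dihydronaphthalen-2-yl)-7-methyl-4-oxo-4H-chromene-5-carboxylate
Conditions: Pd(PPh3)4 (5 mol %), NEt3 (2 equiv), CO (40 atm), MeCN–toluene 1:1, 100 °C
Reagents that add atoms: none
Why: Zerovalent palladium inserts into the C4a–I bond of 20 and takes up CO to give an aroylpalladium iodide which, in the absence of any alcohol, amine N–H or water, can only be consumed by the alkene held four atoms away. The acyl carbon bonds to the terminal CH2 (the future C3) in a 6-endo-trig acylpalladation, so palladium arrives at C2 as an enolate of the C1 ketone (oxa-π-allyl form), and loss of a C3 hydrogen as HPdI, taken up by NEt3, creates the C2=C3 bond and returns zerovalent palladium. The closest known reaction type is exactly this one, the endo-mode carbonylative cyclisation of 2-iodoaryl vinyl ketones to 1,4-naphthoquinones; the only new element is the bulky aryl group on the internal alkene carbon. Ring B is the single ring closed (6-endo) and no stereocentre is formed. Two selectivities are needed: CO insertion before any direct carbopalladation, secured by the high CO pressure and the strained 4-exo or 5-endo alternatives, and endo over 5-exo acyl transfer, secured by the substrate because the exo mode would have to build a quaternary C2 next to the chromone and would end in a primary alkylpalladium with no β-hydrogen and so no productive exit. The quinone regiochemistry (aryl at C2, remote from the C5 oxygen) cannot drift, since C1 and the iodine are fixed on ring A before the step.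

Step 15
Reactants: 21 methyl 8-(5-methoxy-7-methyl-1,4-dioxo-1,4-dihydronaphthalen-2-yl)-7-methyl-4-oxo-4H-chromene-5-carboxylate
Product: 22 methyl 8-(5-hydroxy-7-methyl-1,4-dioxo-1,4-dihydronaphthalen-2-yl)-7-methyl-4-oxo-4H-chromene-5-carboxylate
Conditions: BCl3 (4 equiv), CH2Cl2, −78 → 0 °C; H2O
Reagents that add atoms: none
Why: Peri-carbonyl-assisted ether cleavage, in which boron chelated between the C4 quinone oxygen and the C5 methoxy oxygen removes the only aryl methyl ether, the excess reagent covering the other Lewis-basic carbonyl groups.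

Step 16
Reactants: 22 methyl 8-(5-hydroxy-7-methyl-1,4-dioxo-1,4-dihydronaphthalen-2-yl)-7-methyl-4-oxo-4H-chromene-5-carboxylate
Product: 23 8-(5-hydroxy-7-methyl-1,4-dioxo-1,4-dihydronaphthalen-2-yl)-7-methyl-4-oxo-4H-chromene-5-carboxylic acid (target)
Conditions: H2SO4 (50 % aq.), AcOH, 90 °C
Reagents that add atoms: water, O
Why: Acid-catalysed acyl-oxygen ester hydrolysis, chosen over saponification because hydroxide opens the 2,3-unsubstituted pyranone and degrades the quinone whereas both tolerate aqueous acid, and the non-nucleophilic counter-ion avoids halide addition at C3.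

**Compound list**
1 | 3-methoxy-5-methylbenzoic acid | COc1cc(C)cc(C(=O)O)c1 | starting material
2 | lithium 2-lithio-3-methoxy-5-methylbenzoate | [Li]OC(=O)c1cc(C)cc(OC)c1[Li] | intermediate
3 | 2-iodo-3-methoxy-5-methylbenzoic acid | COc1cc(C)cc(C(=O)O)c1I | intermediate
4 | 2-iodo-3-methoxy-5-methylbenzoyl chloride | COc1cc(C)cc(C(=O)Cl)c1I | intermediate
5 | 3,5-dimethoxytoluene | COc1cc(C)cc(OC)c1 | starting material
6 | (2,6-dimethoxy-4-methylphenyl)lithium | [Li]c1c(OC)cc(C)cc1OC | intermediate
7 | 1-(2,6-dimethoxy-4-methylphenyl)ethan-1-one | CC(=O)c1c(OC)cc(C)cc1OC | intermediate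
8 | 1-(2-hydroxy-6-methoxy-4-methylphenyl)ethan-1-one | CC(=O)c1c(O)cc(C)cc1OC | intermediate
9 | (E)-3-(dimethylamino)-1-(2-hydroxy-6-methoxy-4-methylphenyl)prop-2-en-1-one | CN(C)/C=C/C(=O)c1c(O)cc(C)cc1OC | intermediate
10 | 5-methoxy-7-methyl-4H-chromen-4-one | COc1cc(C)cc2occc(=O)c12 | intermediate
11 | 8-iodo-5-methoxy-7-methyl-4H-chromen-4-one | COc1cc(C)c(I)c2occc(=O)c12 | intermediate
12 | 5-hydroxy-8-iodo-7-methyl-4H-chromen-4-one | Oc1cc(C)c(I)c2occc(=O)c12 | intermediate
13 | 8-iodo-7-methyl-4-oxo-4H-chromen-5-yl trifluoromethanesulfonate | O=S(=O)(Oc1cc(C)c(I)c2occc(=O)c12)C(F)(F)F | intermediate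
14 | (triisopropylsilyl)acetylene | C#C[Si](C(C)C)(C(C)C)C(C)C | starting material
15 | 7-methyl-4-oxo-8-[(triisopropylsilyl)ethynyl]-4H-chromen-5-yl trifluoromethanesulfonate | O=S(=O)(Oc1cc(C)c(C#C[Si](C(C)C)(C(C)C)C(C)C)c2occc(=O)c12)C(F)(F)F | intermediate
16 | carbon monoxide | [C-]#[O+] | starting material
17 | methyl 7-methyl-4-oxo-8-[(triisopropylsilyl)ethynyl]-4H-chromene-5-carboxylate | COC(=O)c1cc(C)c(C#C[Si](C(C)C)(C(C)C)C(C)C)c2occc(=O)c12 | intermediate
18 | methyl 8-ethynyl-7-methyl-4-oxo-4H-chromene-5-carboxylate | COC(=O)c1cc(C)c(C#C)c2occc(=O)c12 | intermediate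
19 | methyl 7-methyl-4-oxo-8-[1-(tributylstannyl)ethenyl]-4H-chromene-5-carboxylate | COC(=O)c1cc(C)c(C(=C)[Sn](CCCC)(CCCC)CCCC)c2occc(=O)c12 | intermediate
20 | methyl 8-[3-(2-iodo-3-methoxy-5-methylphenyl)-3-oxoprop-1-en-2-yl]-7-methyl-4-oxo-4H-chromene-5-carboxylate | C=C(C(=O)c1cc(C)cc(OC)c1I)c1c(C)cc(C(=O)OC)c2c(=O)ccoc12 | intermediate
21 | methyl 8-(5-methoxy-7-methyl-1,4-dioxo-1,4-dihydronaphthalen-2-yl)-7-methyl-4-oxo-4H-chromene-5-carboxylate | COc1cc(C)cc2c1C(=O)C=C(c1c(C)cc(C(=O)OC)c3c(=O)ccoc13)C2=O | intermediate
22 | methyl 8-(5-hydroxy-7-methyl-1,4-dioxo-1,4-dihydronaphthalen-2-yl)-7-methyl-4-oxo-4H-chromene-5-carboxylate | COC(=O)c1cc(C)c(C2=CC(=O)c3c(O)cc(C)cc3C2=O)c2occc(=O)c12 | intermediate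
23 | 8-(5-hydroxy-7-methyl-1,4-dioxo-1,4-dihydronaphthalen-2-yl)-7-methyl-4-oxo-4H-chromene-5-carboxylic acid | Cc1cc(O)c2c(c1)C(=O)C(c1c(C)cc(C(=O)O)c3c(=O)ccoc13)=CC2=O | target

**Step count**
Total steps: 16. Longest linear sequence: 14 (steps 3–16, from 5 to 23).

**Steps most likely to fail**

Step 14. The crowded, twisted 1-arylvinyl unit may slow the 6-endo acylpalladation. The aroylpalladium species could then decarbonylate, be reduced or add intermolecularly. The fallback is a Dötz benzannulation, which builds ring B from a chromium carbene on ring A instead of from an aryl iodide. It sets out from alkyne 18. Commercial 2-bromo-5-methylanisole would be converted (n-BuLi, then Cr(CO)6, then Me3OBF4) into pentacarbonyl[methoxy(2-methoxy-4-methylphenyl)methylidene]chromium F1. Heating this zerovalent chromium complex with 18 in THF at 55 °C should bring about alkyne insertion, CO insertion and electrocyclic closure onto the free ortho carbon. The expected product is methyl 8-(1-hydroxy-4,5-dimethoxy-7-methylnaphthalen-2-yl)-7-methyl-4-oxo-4H-chromene-5-carboxylate F2. The alkyne substituent should end up next to the CO-derived C1–OH, as is usual for terminal alkynes. Oxidation with (NH4)2Ce(NO3)6 in aqueous MeCN strips the chromium, removes the C4 methyl group and comes back to the route at 21.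

Step 13. Three processes may erode the coupling: insertion of zerovalent palladium into the C–I bond of 4 or 20, slow tin-to-palladium transfer from the hindered α-stannane, and protodestannylation by traces of HCl. The fallback forms the C1–C2 bond without palladium by a Claisen-type acylation and adds C3 afterwards as formaldehyde. It sets out from iodo triflate 13.
- Negishi-type coupling at the C–I bond with the Reformatsky reagent BrZnCH2CO2tBu (Pd(dba)2, Q-Phos, THF, rt) would give tert-butyl 2-[7-methyl-4-oxo-5-(trifluoromethylsulfonyloxy)-4H-chromen-8-yl]acetate F3.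
- Methoxycarbonylation under the conditions of step 10 would give methyl 8-(2-tert-butoxy-2-oxoethyl)-7-methyl-4-oxo-4H-chromene-5-carboxylate F4.
- Deprotonation with LiN(SiMe3)2 (2 equiv, THF, −78 °C) and C-acylation with 4 would give the racemic β-keto ester methyl 8-[1-tert-butoxy-3-(2-iodo-3-methoxy-5-methylphenyl)-1,3-dioxopropan-2-yl]-7-methyl-4-oxo-4H-chromene-5-carboxylate F5.
- CF3CO2H in CH2Cl2 would free the β-keto acid 3-(2-iodo-3-methoxy-5-methylphenyl)-2-[5-(methoxycarbonyl)-7-methyl-4-oxo-4H-chromen-8-yl]-3-oxopropanoic acid F6.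
- On warming, this acid loses CO2 to give the deoxybenzoin methyl 8-[2-(2-iodo-3-methoxy-5-methylphenyl)-2-oxoethyl]-7-methyl-4-oxo-4H-chromene-5-carboxylate F7.
- Mannich-type α-methylenation (paraformaldehyde, iPr2NH2·O2CCF3, THF, reflux) comes back to the route at 20.

Step 6. Attack at C6 or at C3 of the pyranone, or low conversion on the acyl-deactivated ring, would spoil the placement of the C8′ handle. The fallback iodinates before ring D exists. It sets out from the symmetric ketone 7, whose two free ring positions are equivalent. N-Iodosuccinimide in CF3CO2H/MeCN would give 1-(3-iodo-2,6-dimethoxy-4-methylphenyl)ethan-1-one F8 as the only possible mono-iodide. BCl3 (1 equiv, CH2Cl2, −78 °C) is expected to cleave the methoxy group wedged between acetyl and iodine, which is forced out of the ring plane and is therefore the more basic one. This would give 1-(2-hydroxy-3-iodo-6-methoxy-4-methylphenyl)ethan-1-one F9. Me2NCH(OMe)2 would then give (E)-3-(dimethylamino)-1-(2-hydroxy-3-iodo-6-methoxy-4-methylphenyl)prop-2-en-1-one F10. Acid closes ring D through the only free phenol, the one next to iodine, and comes back to the route at 11.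

**Further compounds**
F1 | step 14 | pentacarbonyl[methoxy(2-methoxy-4-methylphenyl)methylidene]chromium | COC(c1ccc(C)cc1OC)=[Cr](=C=O)(=C=O)(=C=O)(=C=O)=C=O
F2 | step 14 | methyl 8-(1-hydroxy-4,5-dimethoxy-7-methylnaphthalen-2-yl)-7-methyl-4-oxo-4H-chromene-5-carboxylate | COC(=O)c1cc(C)c(-c2cc(OC)c3c(OC)cc(C)cc3c2O)c2occc(=O)c12
F3 | step 13 | tert-butyl 2-[7-methyl-4-oxo-5-(trifluoromethylsulfonyloxy)-4H-chromen-8-yl]acetate | CC(C)(C)OC(=O)Cc1c(C)cc(OS(=O)(=O)C(F)(F)F)c2c(=O)ccoc12
F4 | step 13 | methyl 8-(2-tert-butoxy-2-oxoethyl)-7-methyl-4-oxo-4H-chromene-5-carboxylate | COC(=O)c1cc(C)c(CC(=O)OC(C)(C)C)c2occc(=O)c12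
F5 | step 13 | methyl 8-[1-tert-butoxy-3-(2-iodo-3-methoxy-5-methylphenyl)-1,3-dioxopropan-2-yl]-7-methyl-4-oxo-4H-chromene-5-carboxylate (racemic) | COC(=O)c1cc(C)c(C(C(=O)OC(C)(C)C)C(=O)c3cc(C)cc(OC)c3I)c2occc(=O)c12
F6 | step 13 | 3-(2-iodo-3-methoxy-5-methylphenyl)-2-[5-(methoxycarbonyl)-7-methyl-4-oxo-4H-chromen-8-yl]-3-oxopropanoic acid (racemic) | COC(=O)c1cc(C)c(C(C(=O)O)C(=O)c3cc(C)cc(OC)c3I)c2occc(=O)c12
F7 | step 13 | methyl 8-[2-(2-iodo-3-methoxy-5-methylphenyl)-2-oxoethyl]-7-methyl-4-oxo-4H-chromene-5-carboxylate | COC(=O)c1cc(C)c(CC(=O)c3cc(C)cc(OC)c3I)c2occc(=O)c12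
F8 | step 6 | 1-(3-iodo-2,6-dimethoxy-4-methylphenyl)ethan-1-one | CC(=O)c1c(OC)cc(C)c(I)c1OC
F9 | step 6 | 1-(2-hydroxy-3-iodo-6-methoxy-4-methylphenyl)ethan-1-one | CC(=O)c1c(OC)cc(C)c(I)c1O
F10 | step 6 | (E)-3-(dimethylamino)-1-(2-hydroxy-3-iodo-6-methoxy-4-methylphenyl)prop-2-en-1-one | CN(C)/C=C/C(=O)c1c(OC)cc(C)c(I)c1O
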